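**Plan**

1. Numbering: ring A is the cyclohexane C10(CH3, C1H=C2H2)–C9–C8(O-acyl)–C7–C6–C5(C4(CH3)=C3H2). Ring C is the γ-lactone O6–C12(=O)–C11(C13H3)(OAc)–C7.
2. Retrosynthesis: cut the O8 and O11 acyl bonds. Cut C1=C2 and C4=C3 back to an aldehyde and a methyl ketone, and fold these into a helper γ-lactone C4(=O)–O–C1H2 (ring B). Remove the C12 carbonyl oxygen and the C11–C13 bond, then cut C7–C11 (leaving an O6-propargyl ether). Last, cut C5–C6 and C9–C10.
3. Enabling feature: on ring A, C1 (on C10), C4 (on C5) and the oxygen on C6 share one face. This is the endo imprint of an (E)-1-oxy-3-silyloxybutadiene (C6–C9) on a 4-methylbutenolide whose C=O is C4 and whose OCH2 is C1.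
4. Forward: ring A closes onto ring B in step 3. Ring C closes in step 4, when the C7=C8 enol silane attacks the O6-propargyl alkyne. Ring B is opened in step 9, ring C becomes the lactone in step 11, and both alkenes arise in one methylenation in step 14.
5. Stereochemistry: C5, C6 and C10 come from the cycloaddition (absolute sense from the chiral boron Lewis acid, relative sense from the cis ring alkene and the endo rule). C7 comes from the short O6 tether, C8 from a thermodynamically governed ketyl reduction, and C11 from convex-face methyl addition.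

Key step: step 3

Convention: β is the face of ring A that carries the C10 methyl group and α is the other face. On ring C, "exo" is the side of H6 and H7 and "endo" is the side of C8. TBS = tert-butyldimethylsilyl.

Assumption: the sense of induction in step 3 is assigned from the binding model that holds for s-trans enoates. If the other face is attacked, the equally available (3aR) catalyst is used.

Assumption: 13 and 16 are drawn as open hydroxy ketones, although they may rest partly as five-membered hemiketals.

**Route**

Step 1
Reactants: 1 prop-2-yn-1-ol; 2 but-3-yn-2-one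
Product: 3 (E)-4-(prop-2-yn-1-yloxy)but-3-en-2-one
Conditions: 1,4-diazabicyclo[2.2.2]octane (10 mol%), CH2Cl2, 0 to 23 °C
Reagents that add atoms: none
Why: Amine-catalysed oxa-Michael addition of an alcohol to an ynone is a standard entry to (E)-β-alkoxy enones, and it puts the later C11–C13 unit on O6 from the start.

Step 2
Reactants: 3 (E)-4-(prop-2-yn-1-yloxy)but-3-en-2-one
Product: 4 (E)-1-(prop-2-yn-1-yloxy)-3-(tert-butyldimethylsilyloxy)buta-1,3-diene
Conditions: TBSOTf (1.1 equiv), Et3N (1.5 equiv), Et2O, 0 °C
Reagents that add atoms: tert-butyldimethylsilyl triflate, CC(C)(C)[Si](C)(C)OS(=O)(=O)C(F)(F)F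
Why: Soft enolisation with O-silylation at the methyl ketone is the usual route to 1-alkoxy-3-silyloxydienes; it leaves the C6=C7 geometry and the alkyne C–H untouched and is run cold because 3 and 4 are propargyl vinyl ethers that could undergo a Claisen shift on heating.

Step 3
Reactants: 4 (E)-1-(prop-2-yn-1-yloxy)-3-(tert-butyldimethylsilyloxy)buta-1,3-diene; 5 4-methylfuran-2(5H)-one
Product: 6 endo cycloadduct (cis-fused rings A and B, C7=C8 enol silane, 6α-propargyloxy)
Conditions: (3aS)-1-(2-methylphenyl)-3,3-diphenyltetrahydro-1H,3H-pyrrolo[1,2-c][1,3,2]oxazaborole (20 mol%), Tf2NH (18 mol%), 4 (1.5 equiv), CH2Cl2, −40 to −20 °C; Et3N quench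
Reagents that add atoms: none
Why: Proposed new method: the N-protonated oxazaborolidine binds the lactone carbonyl oxygen of 5 at the lone pair on the C5 side (backed by a C5–H···O contact) and lowers the LUMO, and the electron-rich diene 4 then adds in a concerted, asynchronous normal-demand [4π+2π] cycloaddition in which C9–C10 forms ahead of C5–C6. The closest known reaction types are oxazaborolidinium-catalysed Diels–Alder additions of 2-silyloxydienes to acrylates, crotonates and unsubstituted unsaturated lactones, and the thermal or Lewis-acid-promoted additions of 1-alkoxy-3-silyloxydienes to butenolides; what is new is enantioselective catalysis on a β-methylbutenolide that has to form the quaternary carbon C10. Ring A (C5–C10) closes as a six-membered ring by suprafacial addition across both components in one step, with ring B carried along unchanged. C5 and C10 inherit the cis geometry of the ring alkene, so C4 and C1 share the α face; C6 follows from the endo transition state (lactone carbonyl under the diene) combined with the E geometry of C6=C7, which puts O6 cis to C4; the absolute sense comes from the catalyst, whose aryl groups cover the Re face of C5 so that the diene reaches the Si face. The step needs regio-, endo- and face selectivity and survival of the enol silane: the two donor oxygens make C9 the nucleophilic terminus that pairs with the β-carbon C10, secondary overlap and the exo preference of the methyl group favour endo addition, the catalyst selects the face, and the robust TBS group, the low temperature and the amine quench protect the enol silane.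

Step 4
Reactants: 6 endo cycloadduct
Product: 7 tricyclic keto lactone (C8 ketone, α-face cis-fused 3-methylenetetrahydrofuran as ring C)
Conditions: (Ph3P)AuCl (5 mol%), AgBF4 (5 mol%), CH2Cl2/MeOH 10:1, 23 °C
Reagents that add atoms: none
Why: Cationic monovalent gold activates the terminal alkyne for a Conia-ene-type 5-exo-dig carbocyclisation of the silyl enol ether, the reaction class that turns 3-(but-3-ynyl)cyclohexenyl silyl ethers into cis-hydrindanones; the O6–C12 tether reaches C7 only from the α face, so C7–C11 forms cis to O6 (H7 β), while MeOH takes up the silyl group and protonates the vinylgold.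

Step 5
Reactants: 7 tricyclic keto lactone
Product: 8 8β-alcohol
Conditions: SmI2 (2.5 equiv), H2O (10 equiv), THF, 0 °C
Reagents that add atoms: none
Why: Ketyl (single-electron) reduction by divalent samarium with water as proton source gives the more stable carbinol, here the equatorial 8β-alcohol, because an 8α oxygen would be syn-diaxial to both O6 and C1H2; the γ-lactone, allyl ether and 1,1-disubstituted alkene are inert to this reagent.

Step 6
Reactants: 8 8β-alcohol
Product: 9 8β-silyl ether
Conditions: TBSOTf (1.2 equiv), 2,6-lutidine (2 equiv), CH2Cl2, 0 °C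
Reagents that add atoms: tert-butyldimethylsilyl triflate, CC(C)(C)[Si](C)(C)OS(=O)(=O)C(F)(F)F
Why: Standard silylation of a secondary alcohol protects O8 against the organometallic and oxidising steps that follow, and its bulk adds to the shielding of the endo face of C11.

Step 7
Reactants: 9 8β-silyl ether
Product: 11 C11 ketone, via spiro ozonide 10 (not isolated)
Conditions: O3, CH2Cl2, −78 °C; then Me2S, −78 to 23 °C
Reagents that add atoms: ozone, [O-][O+]=O
Why: Ozonolysis with reductive work-up cleaves the only C=C bond of 9, and the neutral conditions spare the ketone, which carries β-oxygen substituents on C6 and C8.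

Step 8
Reactants: 11 C11 ketone
Product: 12 tertiary alcohol (C11: CH3 exo, OH endo)
Conditions: MeMgBr (1.2 equiv), THF, −78 °C; then H2O
Reagents that add atoms: methylmagnesium bromide, C[Mg]Br
Why: In this Grignard 1,2-addition the α-alkoxy five-ring ketone reacts far faster than the γ-lactone at −78 °C, and the reagent comes from the convex side of the cis-fused bicycle (the side of H6 and H7) because ring A and the O8 silyl ether block the other side, which places CH3 exo and OH endo as in the target.

Step 9
Reactants: 12 tertiary alcohol
Product: 13 hydroxy ketone (5α-acetyl, 10α-CH2OH)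
Conditions: MeLi (2.2 equiv), THF, −78 °C; then H2O at −78 °C
Reagents that add atoms: methyllithium, [Li]C
Why: After deprotonation of O11–H, mono-addition of MeLi to the γ-lactone stops at the lithium hemiketal at −78 °C and gives the methyl ketone on quenching; C5 holds its configuration because the acetyl group is equatorial.

Step 10
Reactants: 13 hydroxy ketone
Product: 14 O1,O11-diacetate
Conditions: Ac2O (6 equiv), 4-(dimethylamino)pyridine (1 equiv), Et3N, CH2Cl2, 23 to 40 °C
Reagents that add atoms: acetic anhydride, CC(=O)OC(C)=O
Why: Acyl-transfer catalysis acetylates the primary alcohol at once and the hindered tertiary alcohol on longer warming, which installs the final C11 acetate and deactivates C1H2 toward the next oxidation.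

Step 11
Reactants: 14 O1,O11-diacetate
Product: 15 γ-lactone (C12=O)
Conditions: RuCl3·3H2O (5 mol%), NaIO4 (4 equiv), EtOAc/MeCN/H2O, 23 °C
Reagents that add atoms: sodium periodate (oxygen passed on through RuO4), [Na+].[O-]I(=O)(=O)=O
Why: RuO4 oxidation of an ether methylene to the lactone is well known for cis-fused tetrahydrofurans, C12H2 is the only free O–CH2 group, acetates, ketone and silyl ether tolerate the reagent, and the step is placed before any C=C bond exists.

Step 12
Reactants: 15 γ-lactone
Product: 16 primary alcohol
Conditions: [tBu2Sn(OH)Cl]2 (5 mol%), MeOH/THF, 30 °C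
Reagents that add atoms: none
Why: This neutral organotin-catalysed transesterification removes primary acetates much faster than tertiary ones, and it avoids base, which would open ring C by E1cB elimination (C4 ketone, axial C5–H, axial C6–O6 acyloxy group).

Step 13
Reactants: 16 primary alcohol
Product: 17 keto aldehyde
Conditions: 1,1,1-triacetoxy-1,1-dihydro-1,2-benziodoxol-3(1H)-one (1.3 equiv), CH2Cl2, 0 to 23 °C
Reagents that add atoms: none
Why: Dess–Martin oxidation turns the neopentyl alcohol into the non-enolisable aldehyde under mildly acidic conditions that leave the β-acyloxy ketone, acetate and silyl ether alone.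

Step 14
Reactants: 17 keto aldehyde
Product: 18 10α-vinyl 5α-isopropenyl silyl ether
Conditions: Zn, CH2Br2, TiCl4 (reagent pre-formed in THF and aged at 5 °C; excess), CH2Cl2, 0 to 23 °C
Reagents that add atoms: dibromomethane, BrCBr
Why: The non-basic gem-dizinc/titanium reagent of the Takai–Lombardo methylenation converts aldehydes and hindered enolisable ketones into methylene groups without epimerisation or β-elimination and does not touch esters or lactones, so both alkenes form in one operation.

Step 15
Reactants: 18 10α-vinyl 5α-isopropenyl silyl ether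
Product: 19 8β-alcohol of the elemanolide
Conditions: HF·pyridine, THF, 0 to 23 °C
Reagents that add atoms: none
Why: Acidic fluoride cleaves the secondary silyl ether while keeping the medium non-basic, which disfavours acetyl migration from O11 to the nearby O8.

Step 16
Reactants: 19 8β-alcohol of the elemanolide; 20 3-methylbut-3-enoic acid
Product: 21 CNP0106639.1
Conditions: N,N'-dicyclohexylcarbodiimide (1.3 equiv), 4-(dimethylamino)pyridine (10 mol%), CH2Cl2, 0 °C
Reagents that add atoms: none
Why: Steglich esterification acylates the only free hydroxyl group, and the low temperature and small amount of nucleophilic catalyst limit both the shift of the β,γ double bond into conjugation and acetyl migration.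

**Compound list**

1 | prop-2-yn-1-ol | C#CCO | starting material
2 | but-3-yn-2-one | CC(=O)C#C | starting material
3 | (E)-4-(prop-2-yn-1-yloxy)but-3-en-2-one | CC(=O)/C=C/OCC#C | intermediate
4 | (E)-1-(prop-2-yn-1-yloxy)-3-(tert-butyldimethylsilyloxy)buta-1,3-diene (C9H2=C8(OTBS)–C7H=C6H–O6–C12H2–C11≡C13H) | C=C(O[Si](C)(C)C(C)(C)C)/C=C/OCC#C | intermediate
5 | 4-methylfuran-2(5H)-one | CC1=CC(=O)OC1 | starting material
6 | endo cycloadduct: cis-fused 3a-methyl-5-(TBS-oxy)-7-(prop-2-yn-1-yloxy)-3a,4,7,7a-tetrahydroisobenzofuran-1(3H)-one; C1H2, C4=O and O6 on the α face, C10 methyl β | C1[C@]2(C)CC(O[Si](C)(C)C(C)(C)C)=C[C@H](OCC#C)[C@@H]2C(=O)O1 | intermediate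
7 | tricyclic keto lactone: C8 ketone, ring C = O6–C12H2–C11(=C13H2)–C7 cis-fused on the α face (H6, H7 β), ring B intact | C1[C@]2(C)CC(=O)[C@H]3[C@H](OCC3=C)[C@@H]2C(=O)O1 | intermediate
8 | 8β-alcohol of 7 | C1[C@]2(C)C[C@@H](O)[C@H]3[C@H](OCC3=C)[C@@H]2C(=O)O1 | intermediate
9 | 8β-TBS ether of 8 | C1[C@]2(C)C[C@@H](O[Si](C)(C)C(C)(C)C)[C@H]3[C@H](OCC3=C)[C@@H]2C(=O)O1 | intermediate
10 | spiro 1,2,4-trioxolane at C11 (C11–O–C13H2–O–O), spiro centre undefined | C1[C@]2(C)C[C@@H](O[Si](C)(C)C(C)(C)C)[C@H]3[C@H](OCC34OCOO4)[C@@H]2C(=O)O1 | intermediate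
11 | C11 ketone (ring C = tetrahydrofuran-3-one) | C1[C@]2(C)C[C@@H](O[Si](C)(C)C(C)(C)C)[C@H]3[C@H](OCC3=O)[C@@H]2C(=O)O1 | intermediate
12 | tertiary alcohol: C11 bears CH3 exo (side of H6, H7) and OH endo (side of C8) | C1[C@]2(C)C[C@@H](O[Si](C)(C)C(C)(C)C)[C@H]3[C@H](OC[C@@]3(C)O)[C@@H]2C(=O)O1 | intermediate
13 | hydroxy ketone: ring B opened to 5α-acetyl and 10α-CH2OH | OC[C@]1(C)C[C@@H](O[Si](C)(C)C(C)(C)C)[C@H]2[C@H](OC[C@@]2(C)O)[C@@H]1C(C)=O | intermediate
14 | O1,O11-diacetate of 13 | CC(=O)OC[C@]1(C)C[C@@H](O[Si](C)(C)C(C)(C)C)[C@H]2[C@H](OC[C@@]2(C)OC(C)=O)[C@@H]1C(C)=O | intermediate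
15 | γ-lactone: C12H2 of 14 oxidised to C12=O | CC(=O)OC[C@]1(C)C[C@@H](O[Si](C)(C)C(C)(C)C)[C@H]2[C@H](OC(=O)[C@@]2(C)OC(C)=O)[C@@H]1C(C)=O | intermediate
16 | primary alcohol (O1–H free, O11 acetate kept) | OC[C@]1(C)C[C@@H](O[Si](C)(C)C(C)(C)C)[C@H]2[C@H](OC(=O)[C@@]2(C)OC(C)=O)[C@@H]1C(C)=O | intermediate
17 | keto aldehyde (C1 aldehyde on C10, C4 methyl ketone on C5) | O=C[C@]1(C)C[C@@H](O[Si](C)(C)C(C)(C)C)[C@H]2[C@H](OC(=O)[C@@]2(C)OC(C)=O)[C@@H]1C(C)=O | intermediate
18 | 10α-vinyl, 5α-isopropenyl, 8β-OTBS, 11-acetoxy 6,12-olide | C=C[C@]1(C)C[C@@H](O[Si](C)(C)C(C)(C)C)[C@H]2[C@H](OC(=O)[C@@]2(C)OC(C)=O)[C@@H]1C(=C)C | intermediate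
19 | 8β-alcohol of 18 | C=C[C@]1(C)C[C@@H](O)[C@H]2[C@H](OC(=O)[C@@]2(C)OC(C)=O)[C@@H]1C(=C)C | intermediate
20 | 3-methylbut-3-enoic acid | C=C(C)CC(=O)O | starting material
21 | CNP0106639.1 | C=C[C@]1(C)C[C@@H](OC(=O)CC(=C)C)[C@H]2[C@H](OC(=O)[C@@]2(C)OC(C)=O)[C@@H]1C(=C)C | target

**Step count and risks**

Total step count: 16. Longest linear sequence: 16 steps (from 1 or 2 to 21); 5 and 20 are bought.

Steps most likely to fail:

**Step 3.** The hindered β-methylbutenolide may react so slowly that acid-induced breakdown of the diene (loss of the silyl group, Michael-type oligomerisation) outruns the cycloaddition. Facial selectivity may also be poor.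

The fallback gives up catalyst control in favour of a resolution. It sets out from 4 and 5, which are combined without catalyst under high pressure (1.3 GPa, CH2Cl2, 23 °C), a known way to add 1-alkoxy-3-silyloxydienes to β-substituted butenolides and enones. This gives the endo adduct as a racemate, that is 6 together with the mirror-image adduct ent-6 F1. Steps 4 and 5 are run on the racemate, giving 7 beside the mirror-image ketone ent-7 F2 and then 8 beside the mirror-image alcohol ent-8 F3. Esterification with (S)-2-methoxy-2-phenylacetic acid (N,N'-dicyclohexylcarbodiimide, 4-(dimethylamino)pyridine, CH2Cl2) gives the two diastereomers, the methoxyphenylacetate of 8 F4 and the methoxyphenylacetate of ent-8 F5, which are separated by chromatography or crystallisation. Methanolysis of F4 (K2CO3, MeOH, 0 °C) brings the route back at 8.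

**Step 4.** Under the cationic gold and silver salts, protodesilylation of the enol silane or vinylogous loss of propargyl alcohol may occur before the C7–C11 bond forms.

The fallback replaces the ionic closure by a radical one and sets out from 6. N-Bromosuccinimide (THF, −78 °C) converts the enol silane into the 7β-bromo ketone F6. Bu3SnH with Et3B/air (toluene, 23 °C) then generates the C7 radical, which closes 5-exo-dig onto the tethered alkyne. This is the known tin hydride cyclisation of β-bromo propargyl ethers to cis-fused 3-methylenetetrahydrofurans. Hydrogen abstraction by the vinyl radical brings the route back at 7.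

**Step 5.** Protonation of the ketyl-derived intermediate may not follow product stability, so facial selectivity at C8 may be poor, or the hindered ketone may be reduced too slowly.

The fallback uses kinetic hydride delivery followed by inversion and sets out from 7. LiBH(sBu)3 (THF, −78 °C) attacks the open β face and gives the axial 8α-alcohol F7. Mitsunobu reaction with 4-nitrobenzoic acid (PPh3, diisopropyl azodicarboxylate, toluene) inverts C8 to the 8β 4-nitrobenzoate F8. Methanolysis (K2CO3, MeOH, 0 °C) brings the route back at 8.

**Further compounds**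

F1 | step 3 | ent-6, mirror image of the cycloadduct | C1[C@@]2(C)CC(O[Si](C)(C)C(C)(C)C)=C[C@@H](OCC#C)[C@H]2C(=O)O1
F2 | step 3 | ent-7, mirror image of the tricyclic keto lactone | C1[C@@]2(C)CC(=O)[C@@H]3[C@@H](OCC3=C)[C@H]2C(=O)O1
F3 | step 3 | ent-8, mirror image of the 8β-alcohol | C1[C@@]2(C)C[C@H](O)[C@@H]3[C@@H](OCC3=C)[C@H]2C(=O)O1
F4 | step 3 | (S)-2-methoxy-2-phenylacetate of 8 | C1[C@]2(C)C[C@@H](OC(=O)[C@@H](OC)c4ccccc4)[C@H]3[C@H](OCC3=C)[C@@H]2C(=O)O1
F5 | step 3 | (S)-2-methoxy-2-phenylacetate of ent-8 | C1[C@@]2(C)C[C@H](OC(=O)[C@@H](OC)c4ccccc4)[C@@H]3[C@@H](OCC3=C)[C@H]2C(=O)O1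
F6 | step 4 | 7β-bromo-6α-(prop-2-yn-1-yloxy) C8 ketone with ring B intact | C1[C@]2(C)CC(=O)[C@@H](Br)[C@H](OCC#C)[C@@H]2C(=O)O1
F7 | step 5 | 8α-alcohol (C8 epimer of 8) | C1[C@]2(C)C[C@H](O)[C@H]3[C@H](OCC3=C)[C@@H]2C(=O)O1
F8 | step 5 | 8β 4-nitrobenzoate of 8 | C1[C@]2(C)C[C@@H](OC(=O)c4ccc(cc4)[N+](=O)[O-])[C@H]3[C@H](OCC3=C)[C@@H]2C(=O)O1
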